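**Retrosynthetic overview**

- Strategic feature: in the 1,2-dioxene ring (O1–O2–C3–C4=C5–C6), O1 is bonded to C6, which is β to the ester carbonyl C8 through C7, and C3 is a methyl peroxyketal at the ketone oxidation level. The ring is therefore H2O2 plus MeOH added to a (2E,4Z)-6-oxo-2,4-dienoate, and O1–C6 is a conjugate-addition bond.
- The only ring is closed last, by an enantioselective 6-exo peroxy-Michael addition of an acyclic α-methoxy hydroperoxide onto the dienoate (O1–C6). The ketal carbon C3 is then converged by methanol exchange.
- The hydroperoxy ketal comes from a dimethyl ketal, the 4Z alkene from semi-reduction of an enynoate, and the enynoate from Sonogashira coupling of a propargylic ketal with methyl (E)-3-iodoacrylate.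
- The propargylic ketal comes from a silylacetylide and a C19 dienyl Weinreb amide, itself from pentadecanolide (Weinreb opening) and crotonaldehyde (Julia–Kocienski olefination).

Key step: step 11

Remark on numbering: ring atoms are numbered O1–O2–C3–C4=C5–C6 with the methoxy ketal carbon as C3, so the target is (3S,6R). Acyclic precursors are numbered from the ester carbon, so ring C6 is chain C3 and ring C3 is chain C6.

Assumption: the sense of induction of the squaramide catalyst cannot be assigned in advance. The quinine-derived catalyst is written; its quinidine-derived pseudoenantiomer would be used instead if that is the one that delivers 6R.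

**Step 1**
Reactants: 1 ω-pentadecalactone (oxacyclohexadecan-2-one)
Product: 2 15-hydroxy-N-methoxy-N-methylpentadecanamide
Conditions: MeNH(OMe)·HCl, AlMe3, CH2Cl2, 0 °C to rt; aq. KNaC4H4O6 work-up
Reagents that add atoms: N,O-dimethylhydroxylamine hydrochloride, CNOC.Cl
Why: Weinreb aminolysis of the lactone by the aluminium amide formed in situ should open the macrocycle cleanly, leaving an acylating terminus at C1 and a free primary alcohol at C15.

**Step 2**
Reactants: 2 15-hydroxy-N-methoxy-N-methylpentadecanamide
Product: 3 N-methoxy-N-methyl-15-[(1-phenyl-1H-tetrazol-5-yl)sulfanyl]pentadecanamide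
Conditions: 1-phenyl-1H-tetrazole-5-thiol, PPh3, DIAD, THF, 0 °C to rt
Reagents that add atoms: 1-phenyl-1H-tetrazole-5-thiol, Sc1nnnn1-c1ccccc1
Why: Mitsunobu thioetherification of an unhindered primary alcohol with the acidic heteroaryl thiol is expected to proceed without touching the Weinreb amide.

**Step 3**
Reactants: 3 N-methoxy-N-methyl-15-[(1-phenyl-1H-tetrazol-5-yl)sulfanyl]pentadecanamide
Product: 4 N-methoxy-N-methyl-15-[(1-phenyl-1H-tetrazol-5-yl)sulfonyl]pentadecanamide
Conditions: (NH4)6Mo7O24·4H2O (cat.), 30% aq. H2O2, EtOH, 0 °C to rt
Reagents that add atoms: hydrogen peroxide, OO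
Why: Molybdate-catalysed peroxide oxidation of the sulfide to the sulfone should be clean because the molecule carries no other oxidisable group at this stage.

**Step 4**
Reactants: 4 N-methoxy-N-methyl-15-[(1-phenyl-1H-tetrazol-5-yl)sulfonyl]pentadecanamide; 5 (E)-crotonaldehyde
Product: 7 (15E,17E)-N-methoxy-N-methylnonadeca-15,17-dienamide, via potassium sulfonyl carbanion 6 (not isolated)
Conditions: KN(SiMe3)2, DME, −55 °C, 20 min; then 5, −55 °C to rt
Reagents that add atoms: none
Why: In this Julia–Kocienski olefination the sulfone α-CH is far more acidic than the amide α-CH, so only it is metalated; the potassium counter-ion in DME should favour the open transition state that leads to the new E alkene, while the second E alkene comes intact from crotonaldehyde (a minor Z isomer could be equilibrated with catalytic I2 at this robust stage).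

**Step 5**
Reactants: 7 (15E,17E)-N-methoxy-N-methylnonadeca-15,17-dienamide; 8 trimethylsilylacetylene
Product: 10 (17E,19E)-1-(trimethylsilyl)henicosa-17,19-dien-1-yn-3-one, via lithium trimethylsilylacetylide 9 (not isolated)
Conditions: 8, n-BuLi, THF, −78 °C; then 7, −78 to 0 °C; aq. NH4Cl
Reagents that add atoms: none
Why: Acetylide addition to a Weinreb amide should stop at the ketone stage because the chelated tetrahedral adduct survives until work-up.

**Step 6**
Reactants: 10 (17E,19E)-1-(trimethylsilyl)henicosa-17,19-dien-1-yn-3-one
Product: 11 [(17E,19E)-3,3-dimethoxyhenicosa-17,19-dien-1-yn-1-yl]trimethylsilane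
Conditions: HC(OMe)3, MeOH, TsOH·H2O (cat.), rt; Et3N quench
Reagents that add atoms: trimethyl orthoformate, COC(OC)OC; methanol, CO
Why: Acid-catalysed ketalisation with the orthoformate as water scavenger should convert the ynone into its dimethyl ketal, the silyl cap shielding the alkyne terminus from conjugate addition of methanol.

**Step 7**
Reactants: 11 [(17E,19E)-3,3-dimethoxyhenicosa-17,19-dien-1-yn-1-yl]trimethylsilane
Product: 12 (17E,19E)-3,3-dimethoxyhenicosa-17,19-dien-1-yne
Conditions: K2CO3 (cat.), MeOH, 0 °C to rt
Reagents that add atoms: none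
Why: Base-catalysed methanolysis of the alkynyl–silicon bond (protodesilylation) is routine and the ketal is stable to base.

**Step 8**
Reactants: 12 (17E,19E)-3,3-dimethoxyhenicosa-17,19-dien-1-yne; 13 methyl (E)-3-iodoacrylate
Product: 14 methyl (2E,20E,22E)-6,6-dimethoxytetracosa-2,20,22-trien-4-ynoate
Conditions: PdCl2(PPh3)2 (cat.), CuI (cat.), Et3N, THF, degassed, 0 °C to rt
Reagents that add atoms: none
Why: Sonogashira coupling of a terminal alkyne with the activated vinyl iodide should run at room temperature with retention of the E geometry of the acrylate.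

**Step 9**
Reactants: 14 methyl (2E,20E,22E)-6,6-dimethoxytetracosa-2,20,22-trien-4-ynoate
Product: 15 methyl (2E,4Z,20E,22E)-6,6-dimethoxytetracosa-2,4,20,22-tetraenoate
Conditions: Zn dust activated with Cu(OAc)2 and AgNO3, MeOH/H2O (1:1), rt, dark
Reagents that add atoms: none
Why: The Boland semi-reduction delivers both hydrogens to the same face of the conjugated alkyne on the metal surface, which should give the 4Z alkene, while the isolated diene, the enoate and the ketal are expected to survive the neutral medium.

**Step 10**
Reactants: 15 methyl (2E,4Z,20E,22E)-6,6-dimethoxytetracosa-2,4,20,22-tetraenoate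
Product: 16 methyl (2E,4Z,20E,22E)-6-hydroperoxy-6-methoxytetracosa-2,4,20,22-tetraenoate (racemic at C6)
Conditions: H2O2 (anhydrous ethereal solution, excess), camphorsulfonic acid (cat.), Et2O, 0 °C, short reaction time; NaHCO3 quench; used at once, unreacted 15 recycled
Reagents that add atoms: hydrogen peroxide, OO
Why: Acid-catalysed perhydrolysis of a ketal proceeds through the oxocarbenium ion, which the α-effect nucleophile H2O2 captures to give the α-methoxy hydroperoxide; the acidic medium should not trigger the conjugate addition, and short exposure at 0 °C is meant to stop at single exchange and keep the 4Z geometry.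

**Step 11**
Reactants: 16 methyl (2E,4Z,20E,22E)-6-hydroperoxy-6-methoxytetracosa-2,4,20,22-tetraenoate (racemic at C6)
Product: 17 methyl 2-[(6R)-3-methoxy-3-[(14E,16E)-octadeca-14,16-dien-1-yl]-3,6-dihydro-1,2-dioxin-6-yl]acetate as the pair of C3 epimers
Conditions: quinine-derived squaramide 3-{[3,5-bis(trifluoromethyl)phenyl]amino}-4-{[(8α,9S)-6'-methoxycinchonan-9-yl]amino}cyclobut-3-ene-1,2-dione (10 mol %), toluene, −40 °C, to full conversion
Reagents that add atoms: none
Why: Proposed new method: the quinuclidine nitrogen of the catalyst acts as a Brønsted base toward the acidic α-methoxy hydroperoxide while the squaramide N–H pair hydrogen-bonds the ester carbonyl, so the ammonium-paired peroxide oxygen adds to the enoate β-carbon (chain C3, ring C6) inside a chiral pocket and the resulting ester enolate is protonated at C7. The closest known reactions are the achiral amine-promoted intramolecular peroxy-Michael addition of α-methoxy hydroperoxides to enoates, which gives racemic 3-methoxy-1,2-dioxanes, and the enantioselective intramolecular oxa-Michael addition of alcohols to enoates under bifunctional base and hydrogen-bond-donor catalysis; the new element is catalyst control over a hydroperoxide nucleophile. The 1,2-dioxene ring closes in a 6-exo-trig mode, the 4Z alkene holding the OOH group within reach of the β-carbon and becoming the ring C4=C5, whereas attack at the δ-carbon would require a four-membered peroxide and is excluded. C6 (R) is set by the catalyst through its choice of enoate face; the racemic ketal carbon lies 1,4 to the new centre across a flat cis-alkene and should exert little bias, so the two enantiomers of 16 are expected to give the (3S,6R) and (3R,6R) epimers respectively. The step needs enantioface selectivity under kinetic control, which the low temperature protects by suppressing retro-Michael opening and base-induced Kornblum–DeLaMare fragmentation of the product. The substrate suits the reaction because the ketone is masked as a hydroperoxy ketal, which removes nucleophilic epoxidation of a cis-enone as a competitor and leaves no hydrogen on the peroxide-bearing carbon of 16.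

**Step 12**
Reactants: 17 methyl 2-[(6R)-3-methoxy-3-[(14E,16E)-octadeca-14,16-dien-1-yl]-3,6-dihydro-1,2-dioxin-6-yl]acetate as the pair of C3 epimers
Product: 19 xestin B [methyl 2-[(3S,6R)-3-methoxy-3-[(14E,16E)-octadeca-14,16-dien-1-yl]-3,6-dihydro-1,2-dioxin-6-yl]acetate], via cyclic peroxycarbenium ion 18 (not isolated)
Conditions: SiO2 chromatography to collect the (3S,6R) epimer; the (3R,6R) fraction: camphorsulfonic acid (cat.), MeOH, 0 °C to rt, NaHCO3 quench, re-separation, repeated
Reagents that add atoms: methanol, CO
Why: Acid-catalysed alcohol exchange of a peroxyketal passes through the planar peroxycarbenium ion 18, which interconverts the C3 epimers without touching C6; because methoxy can sit pseudo-axial (anomeric) in both epimers, neither is expected to dominate strongly, so the (3S,6R) isomer should be obtainable by separation and recycling of the other.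

**Compound list**

1 | ω-pentadecalactone (oxacyclohexadecan-2-one) | O=C1CCCCCCCCCCCCCCO1 | starting material
2 | 15-hydroxy-N-methoxy-N-methylpentadecanamide | CON(C)C(=O)CCCCCCCCCCCCCCO | intermediate
3 | N-methoxy-N-methyl-15-[(1-phenyl-1H-tetrazol-5-yl)sulfanyl]pentadecanamide | CON(C)C(=O)CCCCCCCCCCCCCCSc1nnnn1-c1ccccc1 | intermediate
4 | N-methoxy-N-methyl-15-[(1-phenyl-1H-tetrazol-5-yl)sulfonyl]pentadecanamide | CON(C)C(=O)CCCCCCCCCCCCCCS(=O)(=O)c1nnnn1-c1ccccc1 | intermediate
5 | (E)-crotonaldehyde | C/C=C/C=O | starting material
6 | potassium salt of the α-sulfonyl carbanion of 4 | CON(C)C(=O)CCCCCCCCCCCCC[CH-]S(=O)(=O)c1nnnn1-c1ccccc1.[K+] | intermediate (not isolated)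
7 | (15E,17E)-N-methoxy-N-methylnonadeca-15,17-dienamide | C/C=C/C=C/CCCCCCCCCCCCCC(=O)N(C)OC | intermediate
8 | trimethylsilylacetylene | C#C[Si](C)(C)C | starting material
9 | lithium (trimethylsilyl)acetylide | [Li]C#C[Si](C)(C)C | intermediate (not isolated)
10 | (17E,19E)-1-(trimethylsilyl)henicosa-17,19-dien-1-yn-3-one | C/C=C/C=C/CCCCCCCCCCCCCC(=O)C#C[Si](C)(C)C | intermediate
11 | [(17E,19E)-3,3-dimethoxyhenicosa-17,19-dien-1-yn-1-yl]trimethylsilane | C/C=C/C=C/CCCCCCCCCCCCCC(OC)(OC)C#C[Si](C)(C)C | intermediate
12 | (17E,19E)-3,3-dimethoxyhenicosa-17,19-dien-1-yne | C/C=C/C=C/CCCCCCCCCCCCCC(OC)(OC)C#C | intermediate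
13 | methyl (E)-3-iodoacrylate | COC(=O)/C=C/I | starting material
14 | methyl (2E,20E,22E)-6,6-dimethoxytetracosa-2,20,22-trien-4-ynoate | C/C=C/C=C/CCCCCCCCCCCCCC(OC)(OC)C#C/C=C/C(=O)OC | intermediate
15 | methyl (2E,4Z,20E,22E)-6,6-dimethoxytetracosa-2,4,20,22-tetraenoate | C/C=C/C=C/CCCCCCCCCCCCCC(OC)(OC)/C=C\C=C\C(=O)OC | intermediate
16 | methyl (2E,4Z,20E,22E)-6-hydroperoxy-6-methoxytetracosa-2,4,20,22-tetraenoate, racemic at C6 | C/C=C/C=C/CCCCCCCCCCCCCC(OC)(OO)/C=C\C=C\C(=O)OC | intermediate
17 | methyl 2-[(6R)-3-methoxy-3-[(14E,16E)-octadeca-14,16-dien-1-yl]-3,6-dihydro-1,2-dioxin-6-yl]acetate, mixture of the (3S,6R) and (3R,6R) epimers | C/C=C/C=C/CCCCCCCCCCCCCC1(OC)C=C[C@@H](CC(=O)OC)OO1 | intermediate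
18 | cyclic peroxycarbenium ion (6R)-6-(2-methoxy-2-oxoethyl)-3-[(14E,16E)-octadeca-14,16-dien-1-yl]-6H-1,2-dioxin-2-ium | C/C=C/C=C/CCCCCCCCCCCCCC1=[O+]O[C@H](CC(=O)OC)C=C1 | intermediate (not isolated)
19 | xestin B, methyl 2-[(3S,6R)-3-methoxy-3-[(14E,16E)-octadeca-14,16-dien-1-yl]-3,6-dihydro-1,2-dioxin-6-yl]acetate | C/C=C/C=C/CCCCCCCCCCCCC[C@@]1(OC)C=C[C@@H](CC(=O)OC)OO1 | target

**Totals**

Total step count: 12. Longest linear sequence: 12 steps (from 1).

**Steps most likely to fail, with fallbacks**

Step 11. The risk is insufficient discrimination between the two enoate faces, or one enantiomer of 16 responding poorly to the catalyst so that the ring forms with low enantiomeric purity at C6. The fallback uses only known chemistry and replaces asymmetric catalysis by resolution. It sets out from 16, which is closed with catalytic Et2NH in CF3CH2OH at room temperature, the established achiral amine-promoted peroxy-Michael closure, to give the racemic dioxene mixture methyl 2-[3-methoxy-3-[(14E,16E)-octadeca-14,16-dien-1-yl]-3,6-dihydro-1,2-dioxin-6-yl]acetate F1. The two racemic diastereomers are separated on silica and each is resolved by preparative HPLC on a polysaccharide chiral stationary phase. The pooled 6R fractions are compound 17, where the route is rejoined; the 6S material is discarded.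

Step 10. The risk is poor control over the degree of exchange, so that unchanged ketal, mono-hydroperoxide and bis-hydroperoxide form together, with erosion of the 4Z geometry on the prolonged acid exposure needed to push conversion. The fallback accepts the over-exchange and moves the methoxy introduction to the cyclic stage. It sets out from 15, which is driven with a large excess of ethereal H2O2 and catalytic camphorsulfonic acid to the achiral geminal bis-hydroperoxide methyl (2E,4Z,20E,22E)-6,6-dihydroperoxytetracosa-2,4,20,22-tetraenoate F2. Being achiral, F2 presents a single substrate to the catalyst of step 11 (or to Et2NH in CF3CH2OH followed by the resolution described above). Closure gives the cyclic hydroperoxy peroxyketal methyl 2-[(6R)-3-hydroperoxy-3-[(14E,16E)-octadeca-14,16-dien-1-yl]-3,6-dihydro-1,2-dioxin-6-yl]acetate F3. Its exocyclic OOH group is then exchanged for OMe with catalytic camphorsulfonic acid in methanol through the same peroxycarbenium ion, which returns the route at 17.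

Step 9. The risk is incomplete or unselective reduction at the hindered propargylic-ketal alkyne, with over-reduction, attack on the enoate or partial Z-to-E isomerisation giving dienoate mixtures. The fallback sets the Z geometry by cross-coupling instead of reduction. It sets out from 12, which undergoes rhodium-catalysed trans-hydroboration through a metal vinylidene ([Rh(cod)Cl]2, P(i-Pr)3, Et3N, pinacolborane, cyclohexane, rt) to give the Z-alkenyl boronate 2-[(1Z,17E,19E)-3,3-dimethoxyhenicosa-1,17,19-trien-1-yl]-4,4,5,5-tetramethyl-1,3,2-dioxaborolane F4. Suzuki–Miyaura coupling of F4 with 13 (Pd(PPh3)4, K3PO4, THF/H2O, rt) should proceed with retention at both alkenes and rejoins the route at 15, bypassing 14.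

**Further compounds**

F1 | step 11 | methyl 2-[3-methoxy-3-[(14E,16E)-octadeca-14,16-dien-1-yl]-3,6-dihydro-1,2-dioxin-6-yl]acetate, racemic mixture of both diastereomers | C/C=C/C=C/CCCCCCCCCCCCCC1(OC)C=CC(CC(=O)OC)OO1
F2 | step 10 | methyl (2E,4Z,20E,22E)-6,6-dihydroperoxytetracosa-2,4,20,22-tetraenoate | C/C=C/C=C/CCCCCCCCCCCCCC(OO)(OO)/C=C\C=C\C(=O)OC
F3 | step 10 | methyl 2-[(6R)-3-hydroperoxy-3-[(14E,16E)-octadeca-14,16-dien-1-yl]-3,6-dihydro-1,2-dioxin-6-yl]acetate, C3 epimers | C/C=C/C=C/CCCCCCCCCCCCCC1(OO)C=C[C@@H](CC(=O)OC)OO1
F4 | step 9 | 2-[(1Z,17E,19E)-3,3-dimethoxyhenicosa-1,17,19-trien-1-yl]-4,4,5,5-tetramethyl-1,3,2-dioxaborolane | C/C=C/C=C/CCCCCCCCCCCCCC(OC)(OC)/C=C\B1OC(C)(C)C(C)(C)O1
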